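**Strategy.** The hexasubstituted arene (C8, C9, C11–C14; abietane numbering, ring B = C5–C10) is not carried in from an aromatic starting material but grown last onto a finished ring B. Its quaternary neighbour C10 is then an ordinary α-carbon of a C9 ketone, set together with C5 by conjugate addition/enolate methylation. The C9 alkenyllithium adds to an isopropyl(isopropoxy)cyclobutenedione, and thermolysis of the resulting 4-hydroxy-4-cyclohexenylcyclobutenone (Moore ring expansion: 4π opening, 6π closure onto C8, tautomerisation) delivers the whole benzene ring with O11, O12, the C13 isopropyl and O14 in place in one operation. C7 oxidation and unveiling of O12 through the quinone finish the synthesis.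

Key step: step 6

Remarks and assumptions (chemistry only):
- Atom labels: C5 = CH bearing isopropenyl, C6 = CH2, C7 = ring ketone carbon, C8/C9 = ring-fusion arene carbons, C10 = quaternary carbon, C11/C12/C14 = oxygenated arene carbons, C13 = arene carbon bearing isopropyl. TBSO = tert-butyldimethylsilyloxy.
- Compounds 1, 2, 8 and all reagents are taken as commercial.
- The catalyst antipode in step 2 is the one that gives the 3S ketone; it is assigned by analogy and must be confirmed.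
- The carbinol centres of 9, 12 and 17 and C8a of 14 form as mixtures that converge later, so they are left undefined.

Step 1
Reactants: 1 allyloxy(tert-butyl)dimethylsilane; 2 2-iodocyclohex-2-en-1-one
Product: 4 2-[3-(TBSO)propyl]cyclohex-2-en-1-one, via B-alkyl-9-BBN 3 (not isolated)
Conditions: 9-BBN, THF, 0 °C to rt; then 2, PdCl2(dppf) (5 mol%), Ph3As, Cs2CO3, DMF/H2O, rt
Reagents that add atoms: none
Why: Anti-Markovnikov hydroboration of the terminal alkene followed by B-alkyl Suzuki–Miyaura coupling with the α-iodoenone should give the 2-alkylenone; no stereocentre is formed.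

Step 2
Reactants: 4 2-[3-(TBSO)propyl]cyclohex-2-en-1-one
Product: 6 (2R,3S)-2-[3-(TBSO)propyl]-2-methyl-3-(prop-1-en-2-yl)cyclohexan-1-one, via magnesium enolate 5 (not isolated)
Conditions: isopropenylmagnesium bromide (1.3 equiv), CuBr·SMe2 (5 mol%), Josiphos-type ferrocenyl diphosphine (6 mol%), t-BuOMe, −78 °C; then MeI (5 equiv), DMPU, −78 to 0 °C
Reagents that add atoms: isopropenylmagnesium bromide C=C(C)[Mg]Br; iodomethane CI
Why: Copper-catalysed asymmetric conjugate addition of the alkenyl Grignard reagent (the chiral ligand selects the enone face and so sets C5) is followed by alkylation of the regiodefined enolate 5, where MeI should attack anti to the neighbouring isopropenyl group and place methyl trans and the silyloxypropyl chain cis to it at C10 (three-component conjugate addition/enolate trapping).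

Step 3
Reactants: 6 (2R,3S)-2-[3-(TBSO)propyl]-2-methyl-3-(prop-1-en-2-yl)cyclohexan-1-one
Product: 7 N'-[(2R,3S)-2-[3-(TBSO)propyl]-2-methyl-3-(prop-1-en-2-yl)cyclohexylidene]-2,4,6-tri(propan-2-yl)benzenesulfonohydrazide
Conditions: 2,4,6-triisopropylbenzenesulfonyl hydrazide (1.1 equiv), PPTS (cat.), 4 Å MS, THF, rt to 40 °C
Reagents that add atoms: 2,4,6-triisopropylbenzenesulfonyl hydrazide CC(C)c1cc(C(C)C)c(S(=O)(=O)NN)c(C(C)C)c1
Why: Acid-catalysed hydrazone formation; C10 is quaternary and C5 is not α to the carbonyl, so neither stereocentre can epimerise.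

Step 4
Reactants: 8 3,4-di(propan-2-yloxy)cyclobut-3-ene-1,2-dione (diisopropyl squarate)
Product: 10 3-(propan-2-yl)-4-(propan-2-yloxy)cyclobut-3-ene-1,2-dione, via carbinol adduct 9 (not isolated)
Conditions: i-PrMgCl (1.05 equiv), THF, −78 °C; then 6 M aq. HCl, CH2Cl2, rt
Reagents that add atoms: isopropylmagnesium chloride CC(C)[Mg]Cl
Why: 1,2-Addition of the Grignard reagent to one squarate carbonyl and acid-induced loss of propan-2-ol (vinylogous ester hydrolysis with allylic transposition) is the standard preparation of 3-alkoxy-4-alkylcyclobutenediones.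

Step 5
Reactants: 7 trisylhydrazone of ketone 6; 10 3-(propan-2-yl)-4-(propan-2-yloxy)cyclobut-3-ene-1,2-dione
Product: 12 4-hydroxy-4-[(5S,6R)-6-[3-(TBSO)propyl]-6-methyl-5-(prop-1-en-2-yl)cyclohex-1-en-1-yl]-2-(propan-2-yl)-3-(propan-2-yloxy)cyclobut-2-en-1-one, via alkenyllithium 11 (not isolated)
Conditions: n-BuLi (2.1 equiv), THF, −78 to 0 °C; then 10, −78 °C; aq. NH4Cl
Reagents that add atoms: none
Why: Shapiro reaction: only C8 carries α-hydrogens, so the C9 alkenyllithium 11 forms regiospecifically and should add 1,2 to the more electrophilic carbonyl of 10 (the one next to C–OiPr; the other is a deactivated vinylogous ester carbonyl), which fixes the cyclobutenone carbon that becomes C11.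

Step 6
Reactants: 12 4-hydroxy-4-cyclohexenylcyclobutenone adduct
Product: 16 tert-butyl{3-[(1R,2S)-5,8-dimethoxy-1-methyl-6-(propan-2-yl)-7-(propan-2-yloxy)-2-(prop-1-en-2-yl)-1,2,3,4-tetrahydronaphthalen-1-yl]propoxy}dimethylsilane, via dienylketene 13 (not isolated), via cyclohexadienone 14 (not isolated), via hydroquinone 15 (not isolated)
Conditions: PhMe (0.01 M, degassed), 110 °C; then K2CO3, Me2SO4, acetone, 56 °C (Ar)
Reagents that add atoms: dimethyl sulfate COS(=O)(=O)OC
Why: Heating opens the cyclobutenone by conrotatory 4π electrocyclic cleavage of the bond between the carbonyl carbon (future C14) and the carbinol carbon (future C11), the hydroxyl rotating outward and the cyclohexenyl group inward, to give (Z)-dienylketene 13; 6π electrocyclisation joins the ketene carbon to C8, and tautomerisation of dienone 14 (loss of the C8 hydrogen) gives hydroquinone 15, which is capped in the same pot by Williamson methylation. The closest known reaction type is the Moore rearrangement of 4-alkenyl-4-hydroxycyclobutenones to hydroquinones and quinones. Ring C is closed by a 6π (hexatriene-type) electrocyclisation of the dienylketene that forms the C8–C14 bond, and aromatisation makes it irreversible. No stereocentre is created: C5 and C10 are spectators (C10 quaternary, C5 remote from any acidic or ionising site), so the configuration from step 2 is carried through. The selectivities needed are the torquoselectivity of the opening, secured by the 4-hydroxyl group whose outward rotation also prevents lactonisation to a furanone, and the placement of substituents, fixed by the constitution of 12: the carbinol carbon next to C–OiPr becomes C11, the ketene carbon next to C–iPr becomes C14, and C8 is the only alkene terminus available. Dilute, degassed conditions and immediate methylation should guard the electron-rich hydroquinone against ketene dimerisation and air oxidation.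

Step 7
Reactants: 16 dimethyl ether of the hydroquinone
Product: 18 (3S,4R)-4-[3-(TBSO)propyl]-5,8-dimethoxy-4-methyl-7-(propan-2-yl)-6-(propan-2-yloxy)-3-(prop-1-en-2-yl)-3,4-dihydronaphthalen-1(2H)-one, via benzylic alcohol 17 (not isolated)
Conditions: DDQ (2.5 equiv), CH2Cl2/H2O, 0 °C to rt
Reagents that add atoms: water O
Why: DDQ benzylic oxidation: hydride abstraction should occur at C7, the only benzylic CH2, whose cation is stabilised by the para isopropoxy (O12) and ortho methoxy (O14) groups; water captures it and a second hydride abstraction gives the aryl ketone, while the isopropyl methine is twisted out of conjugation by its two ortho substituents.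

Step 8
Reactants: 18 C7 ketone with silyl-protected chain
Product: 21 3-[(1R,2S)-5,8-dimethoxy-1-methyl-4-oxo-6-(propan-2-yl)-7-(propan-2-yloxy)-2-(prop-1-en-2-yl)-1,2,3,4-tetrahydronaphthalen-1-yl]propanoic acid, via primary alcohol 19 (not isolated), via aldehyde 20 (not isolated)
Conditions: Jones reagent (CrO3, H2SO4, H2O), acetone, 0 °C
Reagents that add atoms: water O
Why: Jones oxidation: the acidic medium cleaves the primary silyl ether and chromic acid oxidises the alcohol through the aldehyde hydrate to the acid; the aryl ketone, aryl ethers and 1,1-disubstituted alkene should be inert at 0 °C.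

Step 9
Reactants: 21 dimethoxy keto acid
Product: 22 3-[(1R,2S)-1-methyl-4,5,8-trioxo-6-(propan-2-yl)-7-(propan-2-yloxy)-2-(prop-1-en-2-yl)-1,2,3,4,5,8-hexahydronaphthalen-1-yl]propanoic acid
Conditions: (NH4)2Ce(NO3)6 (2.5 equiv), MeCN/H2O, 0 °C
Reagents that add atoms: water O
Why: CAN oxidative demethylation of a hydroquinone dimethyl ether: water adds ipso at the para-related methoxy carbons C11 and C14 and methanol is lost, giving the para-quinone that keeps the C12 isopropoxy group as a vinylogous ester.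

Step 10
Reactants: 22 isopropoxyquinone acid
Product: 24 3-[(1R,2S)-5,7,8-trihydroxy-1-methyl-4-oxo-6-(propan-2-yl)-2-(prop-1-en-2-yl)-1,2,3,4-tetrahydronaphthalen-1-yl]propanoic acid, via hydroxyquinone 23 (not isolated)
Conditions: 2 M aq. NaOH, THF, 0 °C to rt (Ar); then aq. Na2S2O4; then 1 M HCl to pH 3
Reagents that add atoms: sodium hydroxide [Na+].[OH-]
Why: Hydroxide should add to C12 of the alkoxyquinone and expel isopropoxide (addition–elimination on a vinylogous ester), and dithionite then reduces the hydroxyquinone to the hydroquinone, held by the C7=O···HO14 hydrogen bond; C5 is β to the ketone and C10 is quaternary, so neither can epimerise.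

**Compound list**

1 | allyloxy(tert-butyl)dimethylsilane | C=CCO[Si](C)(C)C(C)(C)C | starting material
2 | 2-iodocyclohex-2-en-1-one | O=C1CCCC=C1I | starting material
3 | 9-[3-(TBSO)propyl]-9-borabicyclo[3.3.1]nonane | CC(C)(C)[Si](C)(C)OCCCB1C2CCCC1CCC2 | intermediate
4 | 2-[3-(TBSO)propyl]cyclohex-2-en-1-one | O=C1CCCC=C1CCCO[Si](C)(C)C(C)(C)C | intermediate
5 | bromomagnesium (3S)-2-[3-(TBSO)propyl]-3-(prop-1-en-2-yl)cyclohex-1-en-1-olate | C=C(C)[C@@H]1CCCC(O[Mg]Br)=C1CCCO[Si](C)(C)C(C)(C)C | intermediate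
6 | (2R,3S)-2-[3-(TBSO)propyl]-2-methyl-3-(prop-1-en-2-yl)cyclohexan-1-one | C=C(C)[C@@H]1CCCC(=O)[C@]1(C)CCCO[Si](C)(C)C(C)(C)C | intermediate
7 | N'-[(2R,3S)-2-[3-(TBSO)propyl]-2-methyl-3-(prop-1-en-2-yl)cyclohexylidene]-2,4,6-tri(propan-2-yl)benzenesulfonohydrazide | C=C(C)[C@@H]1CCCC(=NNS(=O)(=O)c2c(C(C)C)cc(C(C)C)cc2C(C)C)[C@]1(C)CCCO[Si](C)(C)C(C)(C)C | intermediate
8 | 3,4-di(propan-2-yloxy)cyclobut-3-ene-1,2-dione (diisopropyl squarate) | CC(C)OC1=C(OC(C)C)C(=O)C1=O | starting material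
9 | 4-hydroxy-4-(propan-2-yl)-2,3-di(propan-2-yloxy)cyclobut-2-en-1-one | CC(C)OC1=C(OC(C)C)C(O)(C(C)C)C1=O | intermediate
10 | 3-(propan-2-yl)-4-(propan-2-yloxy)cyclobut-3-ene-1,2-dione | CC(C)OC1=C(C(C)C)C(=O)C1=O | intermediate
11 | [(5S,6R)-6-[3-(TBSO)propyl]-6-methyl-5-(prop-1-en-2-yl)cyclohex-1-en-1-yl]lithium | C=C(C)[C@@H]1CCC=C([Li])[C@]1(C)CCCO[Si](C)(C)C(C)(C)C | intermediate
12 | 4-hydroxy-4-[(5S,6R)-6-[3-(TBSO)propyl]-6-methyl-5-(prop-1-en-2-yl)cyclohex-1-en-1-yl]-2-(propan-2-yl)-3-(propan-2-yloxy)cyclobut-2-en-1-one (carbinol epimers) | C=C(C)[C@@H]1CCC=C(C2(O)C(OC(C)C)=C(C(C)C)C2=O)[C@]1(C)CCCO[Si](C)(C)C(C)(C)C | intermediate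
13 | (3Z)-4-hydroxy-4-[(5S,6R)-6-[3-(TBSO)propyl]-6-methyl-5-(prop-1-en-2-yl)cyclohex-1-en-1-yl]-2-(propan-2-yl)-3-(propan-2-yloxy)buta-1,3-dien-1-one | C=C(C)[C@@H]1CCC=C(/C(O)=C(OC(C)C)\C(C(C)C)=C=O)[C@]1(C)CCCO[Si](C)(C)C(C)(C)C | intermediate
14 | (5R,6S)-5-[3-(TBSO)propyl]-4-hydroxy-5-methyl-2-(propan-2-yl)-3-(propan-2-yloxy)-6-(prop-1-en-2-yl)-6,7,8,8a-tetrahydronaphthalen-1(5H)-one | C=C(C)[C@@H]1CCC2C(=O)C(C(C)C)=C(OC(C)C)C(O)=C2[C@]1(C)CCCO[Si](C)(C)C(C)(C)C | intermediate
15 | (5R,6S)-5-[3-(TBSO)propyl]-5-methyl-2-(propan-2-yl)-3-(propan-2-yloxy)-6-(prop-1-en-2-yl)-5,6,7,8-tetrahydronaphthalene-1,4-diol | C=C(C)[C@@H]1CCc2c(O)c(C(C)C)c(OC(C)C)c(O)c2[C@]1(C)CCCO[Si](C)(C)C(C)(C)C | intermediate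
16 | tert-butyl{3-[(1R,2S)-5,8-dimethoxy-1-methyl-6-(propan-2-yl)-7-(propan-2-yloxy)-2-(prop-1-en-2-yl)-1,2,3,4-tetrahydronaphthalen-1-yl]propoxy}dimethylsilane | C=C(C)[C@@H]1CCc2c(OC)c(C(C)C)c(OC(C)C)c(OC)c2[C@]1(C)CCCO[Si](C)(C)C(C)(C)C | intermediate
17 | (3S,4R)-4-[3-(TBSO)propyl]-5,8-dimethoxy-4-methyl-7-(propan-2-yl)-6-(propan-2-yloxy)-3-(prop-1-en-2-yl)-1,2,3,4-tetrahydronaphthalen-1-ol (C1 epimers) | C=C(C)[C@@H]1CC(O)c2c(OC)c(C(C)C)c(OC(C)C)c(OC)c2[C@]1(C)CCCO[Si](C)(C)C(C)(C)C | intermediate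
18 | (3S,4R)-4-[3-(TBSO)propyl]-5,8-dimethoxy-4-methyl-7-(propan-2-yl)-6-(propan-2-yloxy)-3-(prop-1-en-2-yl)-3,4-dihydronaphthalen-1(2H)-one | C=C(C)[C@@H]1CC(=O)c2c(OC)c(C(C)C)c(OC(C)C)c(OC)c2[C@]1(C)CCCO[Si](C)(C)C(C)(C)C | intermediate
19 | (3S,4R)-4-(3-hydroxypropyl)-5,8-dimethoxy-4-methyl-7-(propan-2-yl)-6-(propan-2-yloxy)-3-(prop-1-en-2-yl)-3,4-dihydronaphthalen-1(2H)-one | C=C(C)[C@@H]1CC(=O)c2c(OC)c(C(C)C)c(OC(C)C)c(OC)c2[C@]1(C)CCCO | intermediate
20 | 3-[(1R,2S)-5,8-dimethoxy-1-methyl-4-oxo-6-(propan-2-yl)-7-(propan-2-yloxy)-2-(prop-1-en-2-yl)-1,2,3,4-tetrahydronaphthalen-1-yl]propanal | C=C(C)[C@@H]1CC(=O)c2c(OC)c(C(C)C)c(OC(C)C)c(OC)c2[C@]1(C)CCC=O | intermediate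
21 | 3-[(1R,2S)-5,8-dimethoxy-1-methyl-4-oxo-6-(propan-2-yl)-7-(propan-2-yloxy)-2-(prop-1-en-2-yl)-1,2,3,4-tetrahydronaphthalen-1-yl]propanoic acid | C=C(C)[C@@H]1CC(=O)c2c(OC)c(C(C)C)c(OC(C)C)c(OC)c2[C@]1(C)CCC(=O)O | intermediate
22 | 3-[(1R,2S)-1-methyl-4,5,8-trioxo-6-(propan-2-yl)-7-(propan-2-yloxy)-2-(prop-1-en-2-yl)-1,2,3,4,5,8-hexahydronaphthalen-1-yl]propanoic acid | C=C(C)[C@@H]1CC(=O)C2=C(C(=O)C(OC(C)C)=C(C(C)C)C2=O)[C@]1(C)CCC(=O)O | intermediate
23 | 3-[(1R,2S)-7-hydroxy-1-methyl-4,5,8-trioxo-6-(propan-2-yl)-2-(prop-1-en-2-yl)-1,2,3,4,5,8-hexahydronaphthalen-1-yl]propanoic acid | C=C(C)[C@@H]1CC(=O)C2=C(C(=O)C(O)=C(C(C)C)C2=O)[C@]1(C)CCC(=O)O | intermediate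
24 | 3-[(1R,2S)-5,7,8-trihydroxy-1-methyl-4-oxo-6-(propan-2-yl)-2-(prop-1-en-2-yl)-1,2,3,4-tetrahydronaphthalen-1-yl]propanoic acid (CNP0198818.2) | C=C(C)[C@@H]1CC(=O)c2c(O)c(C(C)C)c(O)c(O)c2[C@]1(C)CCC(=O)O | target

**Totals.** Total step count: 10. Longest linear sequence: 9 steps (1, 2, 3, 5, 6, 7, 8, 9, 10); step 4 prepares the cyclobutenedione in parallel.

**Steps most likely to fail, with fallbacks.**

First, step 2. Alkenyl Grignard reagents and α-substituted enones both lie at the edge of copper-catalysed asymmetric conjugate addition. Face selection may be poor, 1,2-addition may compete, and C-methylation of the hindered tetrasubstituted enolate may be incomplete.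

The fallback sets out from 1 and returns at 6; it separates the enantioselective step from the formation of the quaternary centre.
- Hydroboration–iodination of 1 (9-BBN; then I2, NaOMe) should give tert-butyl(3-iodopropoxy)dimethylsilane F1.
- Commercial cyclohex-2-en-1-one is taken through a Rh(I)/BINAP-catalysed Hayashi–Miyaura 1,4-addition of isopropenylboronic acid pinacol ester (antipode chosen for the 3R ketone) to (R)-3-(prop-1-en-2-yl)cyclohexan-1-one F2.
- Formylation at the less hindered α-carbon (HCO2Et, NaH) should give (5R)-2-(hydroxymethylidene)-5-(prop-1-en-2-yl)cyclohexan-1-one F3.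
- The dianion of F3 (KNH2, liquid NH3/THF) is alkylated at the free α'-carbon with F1 to give (5R,6S)-6-[3-(TBSO)propyl]-2-(hydroxymethylidene)-5-(prop-1-en-2-yl)cyclohexan-1-one F4.
- A second dianion formation and MeI, again anti to the isopropenyl group, should give (5S,6R)-6-[3-(TBSO)propyl]-2-(hydroxymethylidene)-6-methyl-5-(prop-1-en-2-yl)cyclohexan-1-one F5.
- Deformylation with aqueous NaOH returns ketone 6.

Second, step 7. The hydride abstraction may lose chemoselectivity: the C7 cation may lose a proton to give the 6,7-alkene, it may be captured by the isopropenyl group, or the silyl ether may be cleaved early (harmless, since step 8 accepts alcohol 19).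

The fallback sets out from 6 and returns at 21; it brings the C7 oxygen in before the arene is built.
- IBX dehydrogenation of 6 toward the only enolisable side should give (5S,6R)-6-[3-(TBSO)propyl]-6-methyl-5-(prop-1-en-2-yl)cyclohex-2-en-1-one F6.
- Copper-catalysed β-borylation (B2pin2, CuCl, NaOt-Bu, MeOH) and NaBO3 oxidation should give (2R,3S)-2-[3-(TBSO)propyl]-5-hydroxy-2-methyl-3-(prop-1-en-2-yl)cyclohexan-1-one F7.
- Silylation (TBSOTf, 2,6-lutidine) gives (2R,3S)-5-(TBSO)-2-[3-(TBSO)propyl]-2-methyl-3-(prop-1-en-2-yl)cyclohexan-1-one F8.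
- Hydrazine gives the hydrazone of F8 F9, and I2/tetramethylguanidine (Barton alkenyl iodide synthesis) gives (5S,6R)-3-(TBSO)-6-[3-(TBSO)propyl]-1-iodo-6-methyl-5-(prop-1-en-2-yl)cyclohex-1-ene F10.
- Iodine–lithium exchange (t-BuLi, −78 °C) and addition to 10 give 4-hydroxy-4-[(5S,6R)-3-(TBSO)-6-[3-(TBSO)propyl]-6-methyl-5-(prop-1-en-2-yl)cyclohex-1-en-1-yl]-2-(propan-2-yl)-3-(propan-2-yloxy)cyclobut-2-en-1-one F11.
- Thermolysis and methylation as in step 6 give tert-butyl{3-[(1R,2S)-4-(TBSO)-5,8-dimethoxy-1-methyl-6-(propan-2-yl)-7-(propan-2-yloxy)-2-(prop-1-en-2-yl)-1,2,3,4-tetrahydronaphthalen-1-yl]propoxy}dimethylsilane F12.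
- Jones oxidation of F12 turns the benzylic silyl ether into the ketone and the primary one into the acid, rejoining the route at 21.

Third, step 10. Addition–elimination at the hindered C12 may be slow, and the acylquinone may degrade in base (attack at C7 with retro-Claisen-type cleavage) or the product may be reoxidised by air.

The fallback sets out from 22 and returns at 24; it reduces first and then removes the isopropyl group with a Lewis acid instead of hydrolysing the quinone.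
- Na2S2O4 in aqueous THF should give 3-[(1R,2S)-5,8-dihydroxy-1-methyl-4-oxo-6-(propan-2-yl)-7-(propan-2-yloxy)-2-(prop-1-en-2-yl)-1,2,3,4-tetrahydronaphthalen-1-yl]propanoic acid F13.
- BCl3 (CH2Cl2, −78 °C, pentamethylbenzene as cation scavenger) should cleave the aryl isopropyl ether selectively and give 24 after aqueous work-up. The low temperature is needed to spare the isopropenyl group.

**Further compounds**

F1 | step 2 | tert-butyl(3-iodopropoxy)dimethylsilane | CC(C)(C)[Si](C)(C)OCCCI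
F2 | step 2 | (R)-3-(prop-1-en-2-yl)cyclohexan-1-one | C=C(C)[C@@H]1CCCC(=O)C1
F3 | step 2 | (5R)-2-(hydroxymethylidene)-5-(prop-1-en-2-yl)cyclohexan-1-one | C=C(C)[C@@H]1CCC(=CO)C(=O)C1
F4 | step 2 | (5R,6S)-6-[3-(TBSO)propyl]-2-(hydroxymethylidene)-5-(prop-1-en-2-yl)cyclohexan-1-one | C=C(C)[C@@H]1CCC(=CO)C(=O)[C@H]1CCCO[Si](C)(C)C(C)(C)C
F5 | step 2 | (5S,6R)-6-[3-(TBSO)propyl]-2-(hydroxymethylidene)-6-methyl-5-(prop-1-en-2-yl)cyclohexan-1-one | C=C(C)[C@@H]1CCC(=CO)C(=O)[C@]1(C)CCCO[Si](C)(C)C(C)(C)C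
F6 | step 7 | (5S,6R)-6-[3-(TBSO)propyl]-6-methyl-5-(prop-1-en-2-yl)cyclohex-2-en-1-one | C=C(C)[C@@H]1CC=CC(=O)[C@]1(C)CCCO[Si](C)(C)C(C)(C)C
F7 | step 7 | (2R,3S)-2-[3-(TBSO)propyl]-5-hydroxy-2-methyl-3-(prop-1-en-2-yl)cyclohexan-1-one (C5 epimers) | C=C(C)[C@@H]1CC(O)CC(=O)[C@]1(C)CCCO[Si](C)(C)C(C)(C)C
F8 | step 7 | (2R,3S)-5-(TBSO)-2-[3-(TBSO)propyl]-2-methyl-3-(prop-1-en-2-yl)cyclohexan-1-one | C=C(C)[C@@H]1CC(O[Si](C)(C)C(C)(C)C)CC(=O)[C@]1(C)CCCO[Si](C)(C)C(C)(C)C
F9 | step 7 | hydrazone of F8 | C=C(C)[C@@H]1CC(O[Si](C)(C)C(C)(C)C)CC(=NN)[C@]1(C)CCCO[Si](C)(C)C(C)(C)C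
F10 | step 7 | (5S,6R)-3-(TBSO)-6-[3-(TBSO)propyl]-1-iodo-6-methyl-5-(prop-1-en-2-yl)cyclohex-1-ene | C=C(C)[C@@H]1CC(O[Si](C)(C)C(C)(C)C)C=C(I)[C@]1(C)CCCO[Si](C)(C)C(C)(C)C
F11 | step 7 | 4-hydroxy-4-[(5S,6R)-3-(TBSO)-6-[3-(TBSO)propyl]-6-methyl-5-(prop-1-en-2-yl)cyclohex-1-en-1-yl]-2-(propan-2-yl)-3-(propan-2-yloxy)cyclobut-2-en-1-one | C=C(C)[C@@H]1CC(O[Si](C)(C)C(C)(C)C)C=C(C2(O)C(OC(C)C)=C(C(C)C)C2=O)[C@]1(C)CCCO[Si](C)(C)C(C)(C)C
F12 | step 7 | tert-butyl{3-[(1R,2S)-4-(TBSO)-5,8-dimethoxy-1-methyl-6-(propan-2-yl)-7-(propan-2-yloxy)-2-(prop-1-en-2-yl)-1,2,3,4-tetrahydronaphthalen-1-yl]propoxy}dimethylsilane | C=C(C)[C@@H]1CC(O[Si](C)(C)C(C)(C)C)c2c(OC)c(C(C)C)c(OC(C)C)c(OC)c2[C@]1(C)CCCO[Si](C)(C)C(C)(C)C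
F13 | step 10 | 3-[(1R,2S)-5,8-dihydroxy-1-methyl-4-oxo-6-(propan-2-yl)-7-(propan-2-yloxy)-2-(prop-1-en-2-yl)-1,2,3,4-tetrahydronaphthalen-1-yl]propanoic acid | C=C(C)[C@@H]1CC(=O)c2c(O)c(C(C)C)c(OC(C)C)c(O)c2[C@]1(C)CCC(=O)O
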